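**Plan**

Numbering (ent-kaurane): ring A = C1(=O), C2=C3, C4(Me2), C5(C6H2OH), spiro C10; lactone = C10, C20H2, O, C7(=O), C8, C9; ring C = C8, C9, C11, C12, C13, C14; ring D = C8, C14, C13, C16(OH, C17H3), C15(=O).
Enabling feature: C8 is quaternary, so C16 is the only enolisable carbon next to the C15 ketone, and it lies 1,3 to C13 across C8–C14; ring D can therefore be closed last by a C16–C13 bond onto a ring C alkene.
Cuts, in retrosynthetic order: C16–O; C13–C16 (ring D); C9–C11 and C8–C14 together (ring C, butadiene [4+2]); C8–C15; lactone C20–O bond and C10–C9; C10–C20; C5–C6.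
Forward: ring A from 4,4-dimethylcyclohexenone (dienone, enantioselective vinylation, formylation, acrylate Michael addition), then the spirolactone, ring C, ring D by palladium, C16 hydroxylation, and release of the C1 enone that is carried as its dioxolane.
Stereochemistry: C5 from the Rh/(R)-BINAP 1,4-addition; C10 by Michael addition anti to the C5 arm; C8 and C9 by suprafacial cycloaddition on the lactone face remote from the C5 arm; C13 by the geometry of the bridge; C16 by exo attack of the oxidant.

Key step: step 13

Assumption: (R)-BINAP is taken to deliver the vinyl group with the facial sense known for Rh/BINAP additions to cyclohexenone, which corresponds to (5R)-4; should the sense be reversed on this dienone, (S)-BINAP is used instead.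

**Step 1**
Reactants: 1 4,4-dimethylcyclohex-2-en-1-one
Product: 2 4,4-dimethylcyclohexa-2,5-dien-1-one
Conditions: DDQ, 1,4-dioxane, reflux
Reagents that add atoms: none
Why: Quinone dehydrogenation of a 4,4-disubstituted cyclohexenone can only introduce the C5=C6 double bond and is the standard entry to the cross-conjugated dienone; no stereocenter is formed.

**Step 2**
Reactants: 2 4,4-dimethylcyclohexa-2,5-dien-1-one; 3 potassium vinyltrifluoroborate, K[CH2=CHBF3]
Product: 4 (5R)-5-ethenyl-4,4-dimethylcyclohex-2-en-1-one
Conditions: [Rh(cod)2]BF4 (3 mol %), (R)-BINAP, Et3N, PhMe/H2O, 25 → 40 °C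
Reagents that add atoms: potassium vinyltrifluoroborate (3), [K+].C=C[B-](F)(F)F
Why: Rhodium-catalysed asymmetric 1,4-addition of an alkenyltrifluoroborate (Hayashi–Miyaura reaction) to one enone unit of a 4,4-disubstituted cyclohexadienone is established; the BINAP-bound vinylrhodium species selects the enone face and so sets C5, and the product keeps one enone whose only enolisable position is the future C10.

**Step 3**
Reactants: 4 (5R)-5-ethenyl-4,4-dimethylcyclohex-2-en-1-one
Product: 6 (5S)-5-(hydroxymethyl)-4,4-dimethylcyclohex-2-en-1-one, via keto aldehyde 5 (not isolated)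
Conditions: O3, CH2Cl2/MeOH, −78 °C; Me2S; then NaBH4, −78 °C
Reagents that add atoms: ozone, [O-][O+]=O
Why: Ozonolysis with reductive work-up cleaves the monosubstituted vinyl group far faster than the hindered, electron-poor enone alkene, and NaBH4 at −78 °C reduces the aldehyde but not the conjugated ketone; reducing the aldehyde cold and without isolation protects the epimerisable C5 center (the descriptor changes only through priorities).

**Step 4**
Reactants: 6 (5S)-5-(hydroxymethyl)-4,4-dimethylcyclohex-2-en-1-one
Product: 7 (5S)-5-[(tert-butyldimethylsilyloxy)methyl]-4,4-dimethylcyclohex-2-en-1-one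
Conditions: TBSCl, imidazole, DMF, 0 °C → rt
Reagents that add atoms: tert-butyldimethylsilyl chloride, CC(C)(C)[Si](C)(C)Cl
Why: Routine silylation of a primary alcohol; the ether is stable to the bases, hydrides and mild acids that follow and falls off in the last step.

**Step 5**
Reactants: 7 (5S)-5-[(tert-butyldimethylsilyloxy)methyl]-4,4-dimethylcyclohex-2-en-1-one; 8 ethyl formate
Product: 9 (5R,6Z)-5-[(tert-butyldimethylsilyloxy)methyl]-6-(hydroxymethylidene)-4,4-dimethylcyclohex-2-en-1-one (enol form of the 6-formyl ketone)
Conditions: NaH, HCO2Et, THF (cat. EtOH), 0 °C → rt; aq. HCl work-up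
Reagents that add atoms: ethyl formate (8), CCOC=O
Why: Claisen-type formylation occurs at the only enolisable carbon (the future C10, since C4 is quaternary) and installs C20 as a hydrogen-bonded hydroxymethylene ketone; C5 is untouched.

**Step 6**
Reactants: 9 hydroxymethylene ketone; 10 methyl acrylate
Product: 11 methyl 3-[(1S,6R)-6-[(tert-butyldimethylsilyloxy)methyl]-1-formyl-5,5-dimethyl-2-oxocyclohex-3-en-1-yl]propanoate
Conditions: methyl acrylate, DBU (10 mol %), MeCN, 0 °C → rt
Reagents that add atoms: methyl acrylate (10), C=CC(=O)OC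
Why: Base-catalysed Michael addition of the acidic 2-formyl ketone builds the quaternary C10; the acrylate approaches the planar enolate anti to the pseudoaxial C5 silyloxymethyl arm, so C9 ends trans and C20 cis to that arm, and catalytic base with an acidic pronucleophile present protonates the ester enolate before it can add to the enone.

**Step 7**
Reactants: 11 formyl keto ester
Product: 13 (6S,11R)-11-[(tert-butyldimethylsilyloxy)methyl]-10,10-dimethyl-2-oxaspiro[5.5]undec-8-ene-3,7-dione, via hydroxy ester 12 (not isolated)
Conditions: LiAlH(OtBu)3 (1.1 equiv), THF, −78 → −20 °C; aq. KNaC4H4O6; then CSA (cat.), PhMe, 60 °C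
Reagents that add atoms: none
Why: The bulky hydride, used in stoichiometric amount, reduces the aldehyde chemoselectively beside the hindered enone and the ester, and the neopentyl 5-hydroxy ester then lactonises under acid catalysis to the spiro δ-lactone (C10, C20, O, C7, C8, C9), helped by the gem-disubstitution at C10; no stereocenter changes.

**Step 8**
Reactants: 13 enone spirolactone
Product: 14 C1 ethylene ketal (1,3-dioxolane) of 13, C2=C3 retained
Conditions: Me3SiOCH2CH2OSiMe3, Me3SiOTf (cat.), CH2Cl2, −78 → −20 °C; pyridine quench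
Reagents that add atoms: 1,2-bis(trimethylsilyloxy)ethane, C[Si](C)(C)OCCO[Si](C)(C)C
Why: Silyl-triflate-catalysed ketalisation with the bis-silyl ether is the aprotic method for enones and tolerates lactone and silyl ether; the alkene cannot migrate because C4 is quaternary, and the ketal removes the enone as a Michael acceptor before the C8 and C16 enolates are made.

**Step 9**
Reactants: 14 ketal spirolactone; 15 propanoyl chloride
Product: 16 8-propanoyl derivative of 14 (β-keto lactone, C8 epimers and enol)
Conditions: LiN(SiMe3)2 (2.2 equiv), THF, −78 °C; EtCOCl; aq. NH4Cl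
Reagents that add atoms: propanoyl chloride (15), CCC(=O)Cl
Why: Crossed Claisen acylation of the lithium lactone enolate at C8 by the acid chloride, run with two equivalents of base because the product is more acidic than 14; the C8 configuration is left open since C8 becomes sp2 in step 10.

**Step 10**
Reactants: 16 β-keto lactone
Product: 19 8-propanoyl C8=C9 unsaturated ketal spirolactone, via selenide 17 (not isolated), via selenoxide 18 (not isolated)
Conditions: PhSeCl, pyridine, CH2Cl2, 0 °C; then 30% H2O2, 0 °C; used at once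
Reagents that add atoms: none
Why: α-Selenenylation of the enolised 1,3-dicarbonyl at C8 followed by selenoxide syn-elimination, which can only take a C9 hydrogen, gives the 2-acyl enoate; C10 is quaternary, so the double bond cannot move out of conjugation.

**Step 11**
Reactants: 19 acyl unsaturated lactone; 20 buta-1,3-diene
Product: 21 cis-fused cyclohexene β-keto lactone (ring C = C8, C9, C11, C12=C13, C14; 8-propanoyl cis to H9; C11 on the C1 side of the lactone)
Conditions: buta-1,3-diene (excess), ZnCl2, Et2O/CH2Cl2, 0 °C → rt, sealed tube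
Reagents that add atoms: buta-1,3-diene (20), C=CC=C
Why: Diels–Alder reaction of a chelated 2-acyl enoate, a dienophile class that accepts a quaternary carbon next to its β-carbon; suprafacial addition makes ring C cis-fused to the lactone, which puts C15 cis to H9 at the new quaternary C8, and the diene should take the face of C8=C9 flanked by the small equatorial ketal oxygen on C1 and not the face covered by the equatorial C5 silyloxymethyl arm, which sets C9 with C11 syn to C1.

**Step 12**
Reactants: 21 cyclohexene β-keto lactone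
Product: 22 Z tert-butyldimethylsilyl enol ether of 21 (C15–OSi, C15=C16)
Conditions: LiN(iPr)2, THF, −78 °C; tBuMe2SiOTf, −78 → 0 °C
Reagents that add atoms: tert-butyldimethylsilyl trifluoromethanesulfonate, CC(C)(C)[Si](C)(C)OS(=O)(=O)C(F)(F)F
Why: Kinetic enolisation of the ethyl ketone, whose only acidic site is C16, gives the Z(O)-enolate because the quaternary C8 group keeps the methyl on the oxygen side, and O-silylation traps it as the Z silyl enol ether.

**Step 13**
Reactants: 22 Z silyl enol ether
Product: 23 16-methyl-15-oxo bicyclo[3.2.1]oct-11-ene spirolactone (ring D closed, C11=C12, drawn as the 16-methyl-endo epimer)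
Conditions: Pd(OAc)2 (0.2 equiv), O2 (1 atm), DMSO, 45 °C
Reagents that add atoms: none
Why: The silyl enol ether transmetalates to Pd(OAc)2 to give an enolate of divalent palladium, whose C16 carbon adds together with the metal across the coordinated C12=C13 alkene (C16 to C13, Pd to C12), and syn β-hydride elimination toward C11 then releases the C11=C12 alkene and zerovalent palladium, which O2 returns to Pd(OAc)2. The closest known reaction type is the palladium-mediated cycloalkenylation of silyl enol ethers onto unactivated alkenes, which gives bicyclo[3.2.1]octanones. Ring D (C8, C14, C13, C16, C15) closes in the 5-exo-trig mode. The new C13 stereocenter is fixed by the tether, because the enol ether on quaternary C8 reaches C13 only from an axial position on ring C and the two-carbon bridge must therefore be cis-1,3; C16 is expected with methyl endo, but its configuration does not matter since step 15 re-enolises it. The step needs attack at C13 and not at C12 (which would give the bicyclo[2.2.2] isomer) and insertion faster than Saegusa-type loss of a C17 hydrogen; the 1,3-relationship of C8 and C13 favours the five-membered closure, only C11 can supply a syn hydrogen once C13 is a bridgehead, and DMSO/O2 conditions are those known to favour insertion over dehydrosilylation.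

**Step 14**
Reactants: 23 bicyclooctene
Product: 24 11,12-dihydro derivative of 23
Conditions: 2-O2NC6H4SO2NHNH2, Et3N, CH2Cl2, rt
Reagents that add atoms: none
Why: Diimide reduction (concerted syn transfer of H2 from HN=NH released by the sulfonylhydrazide) should take the strained C11=C12 bond and leave the ring A C2=C3 bond, whose two allylic carbons are fully substituted, and being metal-free it cannot shift the alkene toward C9; no stereocenter is created.

**Step 15**
Reactants: 24 saturated C15 ketone
Product: 25 16-exo-hydroxy-16-endo-methyl derivative of 24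
Conditions: KN(SiMe3)2, THF, −78 °C; 2-(phenylsulfonyl)-3-phenyloxaziridine; aq. NH4Cl at −78 °C
Reagents that add atoms: 2-(phenylsulfonyl)-3-phenyloxaziridine, O=S(=O)(c1ccccc1)N1OC1c1ccccc1
Why: Enolate hydroxylation with an N-sulfonyloxaziridine: the base removes the only α-hydrogen of the C15 ketone (C16–H) and the oxidant approaches the enolate from the exo face of ring D, away from the C9–C11–C12 bridge, which places the hydroxyl exo and the methyl endo as in the target.

**Step 16**
Reactants: 25 protected hydroxy ketone
Product: 26 target (CNP0530135.1)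
Conditions: 2 M aq. HCl, THF, rt
Reagents that add atoms: water, O
Why: Acid hydrolysis of the allylic dioxolane (through a conjugated oxocarbenium ion) returns the C1 enone directly and the same dilute acid cleaves the primary silyl ether, while the non-enolisable β-keto lactone and the tertiary ketol are inert to these conditions; no stereocenter is touched.

**Compound list**

1 | 4,4-dimethylcyclohex-2-en-1-one | CC1(C)C=CC(=O)CC1 | starting material
2 | 4,4-dimethylcyclohexa-2,5-dien-1-one | CC1(C)C=CC(=O)C=C1 | intermediate
3 | potassium vinyltrifluoroborate, K[CH2=CHBF3] | [K+].C=C[B-](F)(F)F | starting material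
4 | (5R)-5-ethenyl-4,4-dimethylcyclohex-2-en-1-one | CC1(C)C=CC(=O)C[C@@H]1C=C | intermediate
5 | (1S)-2,2-dimethyl-5-oxocyclohex-3-ene-1-carbaldehyde | CC1(C)C=CC(=O)C[C@@H]1C=O | intermediate
6 | (5S)-5-(hydroxymethyl)-4,4-dimethylcyclohex-2-en-1-one | CC1(C)C=CC(=O)C[C@@H]1CO | intermediate
7 | (5S)-5-[(tert-butyldimethylsilyloxy)methyl]-4,4-dimethylcyclohex-2-en-1-one | CC1(C)C=CC(=O)C[C@@H]1CO[Si](C)(C)C(C)(C)C | intermediate
8 | ethyl formate | CCOC=O | starting material
9 | (5R,6Z)-5-[(tert-butyldimethylsilyloxy)methyl]-6-(hydroxymethylidene)-4,4-dimethylcyclohex-2-en-1-one | CC1(C)C=CC(=O)/C(=C\O)[C@@H]1CO[Si](C)(C)C(C)(C)C | intermediate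
10 | methyl acrylate | C=CC(=O)OC | starting material
11 | methyl 3-[(1S,6R)-6-[(tert-butyldimethylsilyloxy)methyl]-1-formyl-5,5-dimethyl-2-oxocyclohex-3-en-1-yl]propanoate | CC1(C)C=CC(=O)[C@@](C=O)(CCC(=O)OC)[C@@H]1CO[Si](C)(C)C(C)(C)C | intermediate
12 | methyl 3-[(1S,6R)-6-[(tert-butyldimethylsilyloxy)methyl]-1-(hydroxymethyl)-5,5-dimethyl-2-oxocyclohex-3-en-1-yl]propanoate | CC1(C)C=CC(=O)[C@@](CO)(CCC(=O)OC)[C@@H]1CO[Si](C)(C)C(C)(C)C | intermediate
13 | (6S,11R)-11-[(tert-butyldimethylsilyloxy)methyl]-10,10-dimethyl-2-oxaspiro[5.5]undec-8-ene-3,7-dione (C9 trans, C20 cis to the C5 arm) | CC1(C)C=CC(=O)[C@]2(COC(=O)CC2)[C@@H]1CO[Si](C)(C)C(C)(C)C | intermediate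
14 | C1 ethylene ketal (1,3-dioxolane) of 13, configuration as in 13 | CC1(C)C=CC5(OCCO5)[C@]2(COC(=O)CC2)[C@@H]1CO[Si](C)(C)C(C)(C)C | intermediate
15 | propanoyl chloride | CCC(=O)Cl | starting material
16 | 8-propanoyl derivative of 14 (C8 epimers and enol) | CC1(C)C=CC5(OCCO5)[C@]2(COC(=O)C(C(=O)CC)C2)[C@@H]1CO[Si](C)(C)C(C)(C)C | intermediate
17 | 8-(phenylselanyl)-8-propanoyl lactone (C8 epimers) | CC1(C)C=CC5(OCCO5)[C@]2(COC(=O)C([Se]c3ccccc3)(C(=O)CC)C2)[C@@H]1CO[Si](C)(C)C(C)(C)C | intermediate
18 | selenoxide of 17 | CC1(C)C=CC5(OCCO5)[C@]2(COC(=O)C([Se](=O)c3ccccc3)(C(=O)CC)C2)[C@@H]1CO[Si](C)(C)C(C)(C)C | intermediate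
19 | 8-propanoyl C8=C9 unsaturated ketal spirolactone | CC1(C)C=CC5(OCCO5)[C@]2(COC(=O)C(C(=O)CC)=C2)[C@@H]1CO[Si](C)(C)C(C)(C)C | intermediate
20 | buta-1,3-diene | C=CC=C | starting material
21 | cis-fused cyclohex-12-ene β-keto lactone (8-propanoyl cis to H9, C11 syn to C1) | CC1(C)C=CC5(OCCO5)[C@]2(COC(=O)[C@@]3(C(=O)CC)CC=CC[C@H]32)[C@@H]1CO[Si](C)(C)C(C)(C)C | intermediate
22 | Z tert-butyldimethylsilyl enol ether of 21 | CC1(C)C=CC5(OCCO5)[C@]2(COC(=O)[C@@]3(/C(O[Si](C)(C)C(C)(C)C)=C/C)CC=CC[C@H]32)[C@@H]1CO[Si](C)(C)C(C)(C)C | intermediate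
23 | 16-methyl-15-oxo bicyclo[3.2.1]oct-11-ene spirolactone (16-methyl endo) | CC1(C)C=CC5(OCCO5)[C@]2(COC(=O)[C@@]34C[C@@H](C=C[C@H]32)[C@@H](C)C4=O)[C@@H]1CO[Si](C)(C)C(C)(C)C | intermediate
24 | 11,12-dihydro derivative of 23 | CC1(C)C=CC5(OCCO5)[C@]2(COC(=O)[C@@]34C[C@@H](CC[C@H]32)[C@@H](C)C4=O)[C@@H]1CO[Si](C)(C)C(C)(C)C | intermediate
25 | 16-exo-hydroxy-16-endo-methyl derivative of 24 | CC1(C)C=CC5(OCCO5)[C@]2(COC(=O)[C@@]34C[C@@H](CC[C@H]32)[C@](C)(O)C4=O)[C@@H]1CO[Si](C)(C)C(C)(C)C | intermediate
26 | target CNP0530135.1 (6,7-seco-ent-kaurane 7,20-lactone; C1 enone, 6-OH, 15-oxo, 16-exo-OH) | CC1(C)C=CC(=O)[C@]2(COC(=O)[C@@]34C[C@@H](CC[C@H]32)[C@](C)(O)C4=O)[C@@H]1CO | target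

**Step count and risks**

Total step count: 16. Longest linear sequence: 16 steps (from 1; all other inputs are commercial).

Step 11 (Diels–Alder). What may go wrong: the dienophile, hindered by the spiro center next to C9, may react too slowly with unactivated butadiene, so that ionisation of the allylic ketal by ZnCl2 or oligomerisation of the acyl enoate takes over, or the diene may add with poor facial selectivity. Fallback, from 14 back to 21, builds ring C stepwise without a Lewis acid. Enolate selenenylation of 14 (LiN(iPr)2, PhSeBr, THF, −78 °C) gives the 8-(phenylselanyl) lactone F1, and oxidative syn-elimination (H2O2, pyridine, 0 °C) gives the C8=C9 unsaturated spirolactone F2. Copper-mediated conjugate allylation (CH2=CHCH2MgBr, CuBr·SMe2, Me3SiCl, THF, −78 °C) on the face remote from the C5 arm gives the 9-allyl lactone F3. Enolate alkylation (LiN(iPr)2, allyl bromide) trans to the C9 allyl group gives the 8,9-trans-diallyl lactone F4. A second enolisation and aldol addition to propanal, again anti to the C9 allyl group, gives the quaternary aldol F5, and Dess–Martin oxidation gives the 8-propanoyl 8,9-cis-diallyl lactone F6. Ring-closing metathesis (second-generation Grubbs catalyst, CH2Cl2, 40 °C) closes the C12=C13 cyclohexene and returns 21.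

Step 13 (palladium cyclisation). What may go wrong: the palladium enolate may lose a C17 hydrogen (dehydrosilylation to the vinyl ketone) faster than it inserts the ring alkene, or closure may occur at C12 to give the bicyclo[2.2.2] skeleton. Fallback, from 22 to 24, forms the same C13–C16 bond by a radical. Bromination of the silyl enol ether with NBS (THF, −78 °C) gives the 16-bromo ketone F7. Bu3SnH with AIBN (PhH, 80 °C, slow addition) then generates the C16 α-keto radical, which closes 5-exo onto C13; the C12 radical is reduced by the stannane, giving 24 directly, and either C16 epimer serves in step 15.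

Step 14 (diimide reduction). What may go wrong: competitive reduction of the ring A C2=C3 bond, or incomplete reduction of the hindered C11=C12 bond. Fallback, from 23 to 26, gives up the selectivity and restores C2=C3 at the end. Hydrogenation of both alkenes (H2, Pd/C, EtOAc) gives the tetrahydro ketal F8, and hydroxylation as in step 15 gives the 16-hydroxy ketone F9. Ketal exchange (I2 cat., acetone, rt) frees the C1 ketone with the silyl ether intact, F10. IBX (DMSO, 70 °C) desaturates C2–C3, the only position open since C10 is quaternary, to the enone silyl ether F11, and 2 M aq. HCl in THF cleaves the silyl ether to 26.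

**Further compounds**

F1 | step 11 | 8-(phenylselanyl) ketal spirolactone (C8 epimers) | CC1(C)C=CC5(OCCO5)[C@]2(COC(=O)C([Se]c3ccccc3)C2)[C@@H]1CO[Si](C)(C)C(C)(C)C
F2 | step 11 | C8=C9 unsaturated ketal spirolactone | CC1(C)C=CC5(OCCO5)[C@]2(COC(=O)C=C2)[C@@H]1CO[Si](C)(C)C(C)(C)C
F3 | step 11 | 9-allyl ketal spirolactone (allyl syn to C1) | CC1(C)C=CC5(OCCO5)[C@]2(COC(=O)C[C@H]2CC=C)[C@@H]1CO[Si](C)(C)C(C)(C)C
F4 | step 11 | 8,9-trans-diallyl ketal spirolactone | CC1(C)C=CC5(OCCO5)[C@]2(COC(=O)[C@H](CC=C)[C@H]2CC=C)[C@@H]1CO[Si](C)(C)C(C)(C)C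
F5 | step 11 | 8-(1-hydroxypropyl) 8,9-cis-diallyl ketal spirolactone (carbinol epimers) | CC1(C)C=CC5(OCCO5)[C@]2(COC(=O)[C@@](C(O)CC)(CC=C)[C@H]2CC=C)[C@@H]1CO[Si](C)(C)C(C)(C)C
F6 | step 11 | 8-propanoyl 8,9-cis-diallyl ketal spirolactone | CC1(C)C=CC5(OCCO5)[C@]2(COC(=O)[C@@](C(=O)CC)(CC=C)[C@H]2CC=C)[C@@H]1CO[Si](C)(C)C(C)(C)C
F7 | step 13 | 16-bromo derivative of 21 (C16 epimers) | CC1(C)C=CC5(OCCO5)[C@]2(COC(=O)[C@@]3(C(=O)C(C)Br)CC=CC[C@H]32)[C@@H]1CO[Si](C)(C)C(C)(C)C
F8 | step 14 | 2,3,11,12-tetrahydro derivative of 23 | CC1(C)CCC5(OCCO5)[C@]2(COC(=O)[C@@]34C[C@@H](CC[C@H]32)[C@@H](C)C4=O)[C@@H]1CO[Si](C)(C)C(C)(C)C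
F9 | step 14 | 16-exo-hydroxy derivative of F8 | CC1(C)CCC5(OCCO5)[C@]2(COC(=O)[C@@]34C[C@@H](CC[C@H]32)[C@](C)(O)C4=O)[C@@H]1CO[Si](C)(C)C(C)(C)C
F10 | step 14 | C1 ketone from F9, silyl ether retained (2,3-dihydro-F11) | CC1(C)CCC(=O)[C@]2(COC(=O)[C@@]34C[C@@H](CC[C@H]32)[C@](C)(O)C4=O)[C@@H]1CO[Si](C)(C)C(C)(C)C
F11 | step 14 | 6-O-tert-butyldimethylsilyl ether of 26 | CC1(C)C=CC(=O)[C@]2(COC(=O)[C@@]34C[C@@H](CC[C@H]32)[C@](C)(O)C4=O)[C@@H]1CO[Si](C)(C)C(C)(C)C
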